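**Retrosynthetic overview**
1. Feature: the oxane ring (O1, C2–C6) carries the ring A ethyl arm at C2, OH at C4 and ring B at C6, all cis and equatorial (2S,4R,6S). Oxygen at C4 between cis carbon substituents at C2 and C6 is the pattern left when an aldehyde C=O adds endo across a 4-alkyl-2-silyloxy-1,3-diene.
2. Endgame disconnections: the three aryl pivalates (methanolysis), the C4–H bond (axial hydride to the oxan-4-one) and the C3=C4 silyl enol ether (hydrolysis).
3. Key disconnection: O1–C2 and C5–C6 together, in one catalytic enantioselective oxa-[4+2] cycloaddition of the ring A silyloxydiene with the ring B aldehyde.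
4. The diene comes from eugenol (acylation, hydroboration–oxidation, alcohol oxidation, Wittig enone synthesis, soft enolisation). The aldehyde comes from 5-hydroxyvanillin (bis-acylation).
5. Ring order: rings A and B are bought. The oxane is the only ring formed, and it forms in the key step.

Key step: step 7

Assumption: the sense of induction is assigned by analogy, since the (1R,2S)-aminoindanol chromium catalyst is known to give the R configuration at the aldehyde-derived carbon when the aldehyde substituent ranks second; the (1S,2R) catalyst is therefore used for 6S, and the equally available antipode would replace it if Mosher ester analysis of the C4 alcohol showed the opposite series.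

**Step 1**
Reactants: 1 eugenol (4-allyl-2-methoxyphenol)
Product: 2 4-allyl-2-methoxyphenyl pivalate
Conditions: PivCl, Et3N, DMAP (cat.), CH2Cl2, 0 °C to rt
Reagents that add atoms: pivaloyl chloride, CC(C)(C)C(=O)Cl
Why: DMAP-catalysed acylation masks the acidic phenol for the borane, ylide and silyl triflate chemistry ahead, in a form that can later be removed without hydrogenolysis, which would endanger the benzylic C6–O1 bond.

**Step 2**
Reactants: 2 4-allyl-2-methoxyphenyl pivalate
Product: 4 4-(3-hydroxypropyl)-2-methoxyphenyl pivalate, via B-alkyl-9-BBN adduct 3 (not isolated)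
Conditions: 9-BBN, THF, 0 °C to rt; then 3 M aq NaOAc, 30 % H2O2, 0 °C to rt
Reagents that add atoms: 9-borabicyclo[3.3.1]nonane, B1C2CCCC1CCC2 (boron unit of 3); hydrogen peroxide, OO (hydroxyl oxygen of 4)
Why: In this hydroboration–oxidation the bulky 9-BBN places boron on the terminal allyl carbon, and acetate-buffered peroxide oxidises the C–B bond below the pH at which hydroperoxide anion would cleave the aryl ester.

**Step 3**
Reactants: 4 4-(3-hydroxypropyl)-2-methoxyphenyl pivalate
Product: 5 2-methoxy-4-(3-oxopropyl)phenyl pivalate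
Conditions: TEMPO (10 mol %), PhI(OAc)2, CH2Cl2, rt
Reagents that add atoms: none
Why: The TEMPO (oxoammonium) oxidation stops at the aldehyde under water-free, near-neutral conditions that leave the ester and the acylated ring A untouched.

**Step 4**
Reactants: 5 2-methoxy-4-(3-oxopropyl)phenyl pivalate; 6 1-(triphenylphosphoranylidene)propan-2-one
Product: 7 (E)-6-(3-methoxy-4-pivaloyloxyphenyl)hex-3-en-2-one
Conditions: CH2Cl2, 40 °C
Reagents that add atoms: none
Why: The Wittig reaction of a carbonyl-stabilised ylide leads to the E-enone, and the low basicity of the ylide spares the enolisable aldehyde and the aryl ester.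

**Step 5**
Reactants: 7 (E)-6-(3-methoxy-4-pivaloyloxyphenyl)hex-3-en-2-one
Product: 8 (E)-2-triethylsilyloxy-6-(3-methoxy-4-pivaloyloxyphenyl)hexa-1,3-diene
Conditions: TESOTf, Et3N, Et2O, −78 to 0 °C; cold aq NaHCO3 work-up, Et3N-washed silica
Reagents that add atoms: triethylsilyl trifluoromethanesulfonate, CC[Si](CC)(CC)OS(=O)(=O)C(F)(F)F
Why: In this soft enolisation O-silylation of the enone makes the unhindered α'-methyl protons the most accessible acidic ones, so Et3N should give the cross-conjugated 2-silyloxydiene rather than the linear dienol ether from γ-deprotonation, with the E alkene untouched.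

**Step 6**
Reactants: 9 3,4-dihydroxy-5-methoxybenzaldehyde (5-hydroxyvanillin)
Product: 10 3-methoxy-4,5-bis(pivaloyloxy)benzaldehyde
Conditions: PivCl (2.5 equiv), Et3N, DMAP (cat.), CH2Cl2, 0 °C to rt
Reagents that add atoms: pivaloyl chloride, CC(C)(C)C(=O)Cl
Why: DMAP-catalysed acylation of both catechol hydroxyls removes the protons that would quench diene and catalyst, and it lowers the donor power of ring B so that the formyl group becomes more electrophilic.

**Step 7**
Reactants: 8 (E)-2-triethylsilyloxy-6-(3-methoxy-4-pivaloyloxyphenyl)hexa-1,3-diene; 10 3-methoxy-4,5-bis(pivaloyloxy)benzaldehyde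
Product: 11 (2S,6S)-2-[2-(3-methoxy-4-pivaloyloxyphenyl)ethyl]-6-[3-methoxy-4,5-bis(pivaloyloxy)phenyl]-4-triethylsilyloxy-5,6-dihydro-2H-pyran (2,6-cis, C3=C4 enol ether)
Conditions: (L)CrCl (10 mol %, trivalent chromium; LH2 = (1S,2R)-1-{[3-(1-adamantyl)-2-hydroxy-5-methylbenzylidene]amino}indan-2-ol), powdered 4 Å MS, acetone (ca. 2 M), rt
Reagents that add atoms: none
Why: The formyl oxygen of 10 binds the trivalent chromium centre and the diene adds in a concerted but asynchronous oxa-[4+2] event in which C1 of the silyl enol ether unit bonds to the formyl carbon (C5–C6) slightly ahead of O1–C2, which is the known hetero-Diels–Alder reaction of 4-alkyl-2-silyloxydienes with aldehydes under tridentate Schiff base chromium chloride catalysts. The oxane, the only ring formed, is closed by cycloaddition with both ring bonds made in one transition state, and it emerges as the C3=C4 triethylsilyl enol ether. C6 is set by the catalyst, whose adamantyl and indane walls should leave only the si face of the bound aldehyde open (6S). C2 is set relative to C6 by the endo placement of ring B over the E-configured diene, which brings the outward-pointing ethyl arm and the aryl group cis (2S). The regiochemistry needed is fixed by the 2-silyloxy group, which makes C1 the nucleophilic terminus, and chemoselectivity rests on 10 being non-enolisable and activated by its two acyloxy groups while the hindered pivalate carbonyls should not compete for chromium. The sieves keep water away from both the hydrolysable diene and the catalyst site.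

**Step 8**
Reactants: 11 cycloadduct
Product: 12 (2S,6S)-2-[2-(3-methoxy-4-pivaloyloxyphenyl)ethyl]-6-[3-methoxy-4,5-bis(pivaloyloxy)phenyl]oxan-4-one
Conditions: 1 M aq HCl, THF, 0 °C
Reagents that add atoms: none
Why: Acid hydrolysis of the silyl enol ether (protonation at C3, silicon passed to water) is mild enough that neither the pivalates nor the β-alkoxy ketone (retro-oxa-Michael) should respond, so C2 and C6 are kept.

**Step 9**
Reactants: 12 oxan-4-one
Product: 13 (2S,4R,6S)-2-[2-(3-methoxy-4-pivaloyloxyphenyl)ethyl]-6-[3-methoxy-4,5-bis(pivaloyloxy)phenyl]oxan-4-ol (all-cis)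
Conditions: NaBH4, MeOH/THF 1:1, −40 °C; aq NH4Cl
Reagents that add atoms: none
Why: In this substrate-controlled borohydride reduction the chair holds the C2 and C6 groups equatorial, so the small hydride should attack C4 along the axial trajectory and give the equatorial 4R alcohol.

**Step 10**
Reactants: 13 tripivalate alcohol
Product: 14 (2S,4R,6S)-6-(3,4-dihydroxy-5-methoxyphenyl)-2-[2-(4-hydroxy-3-methoxyphenyl)ethyl]oxan-4-ol (target)
Conditions: NaOMe (4 equiv), degassed MeOH, Ar, 0 °C to rt; AcOH quench under Ar
Reagents that add atoms: none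
Why: In this Zemplén-type transesterification the phenoxide leaving groups let even pivalates exchange with methoxide at or below room temperature, no stereocentre is touched, and exclusion of oxygen protects the ring B catecholate.

**Compound list**
1 | eugenol | C=CCc1ccc(O)c(OC)c1 | starting material
2 | 4-allyl-2-methoxyphenyl pivalate | C=CCc1ccc(OC(=O)C(C)(C)C)c(OC)c1 | intermediate
3 | B-[3-(3-methoxy-4-pivaloyloxyphenyl)propyl]-9-borabicyclo[3.3.1]nonane | COc1cc(CCCB2C3CCCC2CCC3)ccc1OC(=O)C(C)(C)C | intermediate
4 | 4-(3-hydroxypropyl)-2-methoxyphenyl pivalate | CC(C)(C)C(=O)Oc1ccc(CCCO)cc1OC | intermediate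
5 | 2-methoxy-4-(3-oxopropyl)phenyl pivalate | CC(C)(C)C(=O)Oc1ccc(CCC=O)cc1OC | intermediate
6 | 1-(triphenylphosphoranylidene)propan-2-one | CC(=O)C=P(c1ccccc1)(c1ccccc1)c1ccccc1 | starting material
7 | (E)-6-(3-methoxy-4-pivaloyloxyphenyl)hex-3-en-2-one | CC(=O)/C=C/CCc1ccc(OC(=O)C(C)(C)C)c(OC)c1 | intermediate
8 | (E)-2-triethylsilyloxy-6-(3-methoxy-4-pivaloyloxyphenyl)hexa-1,3-diene | C=C(O[Si](CC)(CC)CC)/C=C/CCc1ccc(OC(=O)C(C)(C)C)c(OC)c1 | intermediate
9 | 3,4-dihydroxy-5-methoxybenzaldehyde | COc1cc(C=O)cc(O)c1O | starting material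
10 | 3-methoxy-4,5-bis(pivaloyloxy)benzaldehyde | O=Cc1cc(OC(=O)C(C)(C)C)c(OC(=O)C(C)(C)C)c(OC)c1 | intermediate
11 | (2S,6S)-cis cycloadduct, C3=C4 triethylsilyl enol ether | CC(C)(C)C(=O)Oc1ccc(CC[C@H]2C=C(O[Si](CC)(CC)CC)C[C@@H](c3cc(OC(=O)C(C)(C)C)c(OC(=O)C(C)(C)C)c(OC)c3)O2)cc1OC | intermediate
12 | (2S,6S)-cis-2,6-disubstituted oxan-4-one tripivalate | CC(C)(C)C(=O)Oc1ccc(CC[C@H]2CC(=O)C[C@@H](c3cc(OC(=O)C(C)(C)C)c(OC(=O)C(C)(C)C)c(OC)c3)O2)cc1OC | intermediate
13 | (2S,4R,6S)-all-cis oxan-4-ol tripivalate | CC(C)(C)C(=O)Oc1ccc(CC[C@H]2C[C@@H](O)C[C@@H](c3cc(OC(=O)C(C)(C)C)c(OC(=O)C(C)(C)C)c(OC)c3)O2)cc1OC | intermediate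
14 | (2S,4R,6S)-6-(3,4-dihydroxy-5-methoxyphenyl)-2-[2-(4-hydroxy-3-methoxyphenyl)ethyl]oxan-4-ol | COc1cc(CC[C@H]2C[C@@H](O)C[C@@H](c3cc(O)c(O)c(OC)c3)O2)ccc1O | target

Total step count: 10. Longest linear sequence: 9 (steps 1–5 and 7–10, from eugenol).

**Steps most likely to fail**

First, step 7.
- Turnover may be slow with a bulky, solid aromatic aldehyde, so that hydrolysis of the diene competes.
- Facial selectivity may erode, or the reaction may leak into an open-chain aldol pathway.
- The fallback sets out from 8 and 10 and comes back at 12, and it joins the same two partners stepwise.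
- A catalytic enantioselective Mukaiyama aldol addition forms only C5–C6. It uses (R)-2-butyl-4-(1H-indol-3-ylmethyl)-3-tosyl-1,3,2-oxazaborolidin-5-one (20 mol %, EtCN, −78 °C). This antipode is expected, by analogy with benzaldehyde, to open the si face of 10.
- The addition should give the (S)-β-triethylsilyloxy enone F1. Treatment with 1 M HCl in THF then frees the (S)-β-hydroxy enone F2.
- Amberlyst-15 in CH2Cl2 closes O1–C2 by a 6-endo-trig oxa-Michael addition under thermodynamic control. The C6 centre steers C2 into the diequatorial cis arrangement of 12.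

Second, step 5.
- Competing γ-deprotonation may give the linear dienol ether.
- Protodesilylation on handling may occur, or amine and triflate salts may be carried over and block the chromium catalyst.
- The fallback avoids any diene. It sets out from 10 and 5 and comes back at 13.
- Keck allylation of 10 ((S)-BINOL, Ti(OiPr)4, 4 Å MS, allyltributylstannane, CH2Cl2, −20 °C) should give the (S)-homoallylic alcohol F3 and sets C6.
- Prins cyclisation of F3 with aldehyde 5 (TFA, CH2Cl2, 0 °C to rt) passes through an all-equatorial chair oxocarbenium ion. It should give the all-cis oxan-4-yl trifluoroacetate F4.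
- Ring B, acylated and carrying its methoxy group meta to C6, is a poor cation stabiliser. This should hold back oxonia-Cope scrambling.
- NaHCO3 in MeOH removes only the trifluoroacetate and delivers 13.

Third, step 10.
- The ring B catecholate may be oxidised by air, or the hindered esters may be cleaved incompletely.
- Base may open C6–O1 through a para-quinone methide.
- The fallback sets out from 12 and comes back at 14, and it replaces solvolysis by reduction.
- Excess LiAlH4 in THF, −78 to 0 °C, should first reduce the ketone by axial delivery and then cleave the three esters.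
- The phenols stay bound to aluminium until a degassed acidic quench (aq KHSO4).
- No compound outside the list is made (entry F0).

**Further compounds**
F1 | step 7 | (S,E)-1-[3-methoxy-4,5-bis(pivaloyloxy)phenyl]-7-(3-methoxy-4-pivaloyloxyphenyl)-1-triethylsilyloxyhept-4-en-3-one | CC(C)(C)C(=O)Oc1ccc(CC/C=C/C(=O)C[C@@H](c2cc(OC(=O)C(C)(C)C)c(OC(=O)C(C)(C)C)c(OC)c2)O[Si](CC)(CC)CC)cc1OC
F2 | step 7 | (S,E)-1-hydroxy-1-[3-methoxy-4,5-bis(pivaloyloxy)phenyl]-7-(3-methoxy-4-pivaloyloxyphenyl)hept-4-en-3-one | CC(C)(C)C(=O)Oc1ccc(CC/C=C/C(=O)C[C@@H](c2cc(OC(=O)C(C)(C)C)c(OC(=O)C(C)(C)C)c(OC)c2)O)cc1OC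
F3 | step 5 | (S)-1-[3-methoxy-4,5-bis(pivaloyloxy)phenyl]but-3-en-1-ol | C=CC[C@@H](c1cc(OC(=O)C(C)(C)C)c(OC(=O)C(C)(C)C)c(OC)c1)O
F4 | step 5 | (2S,4R,6S)-2-[2-(3-methoxy-4-pivaloyloxyphenyl)ethyl]-6-[3-methoxy-4,5-bis(pivaloyloxy)phenyl]oxan-4-yl trifluoroacetate | CC(C)(C)C(=O)Oc1ccc(CC[C@H]2C[C@@H](OC(=O)C(F)(F)F)C[C@@H](c3cc(OC(=O)C(C)(C)C)c(OC(=O)C(C)(C)C)c(OC)c3)O2)cc1OC
F0 | step 10 | none | none
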